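Ring B (labdane numbering) is read as a Diels–Alder cyclohexene. One intramolecular [4+2] cycloaddition of an open-chain trienal makes the ring-fusion bond C5–C10 and the bond C6–C7 together: the chain C1–C4 with its gem-dimethyl carbon is the tether that becomes ring A, C5=C6 is an enal dienophile, and C7=C8–C9=C10 is a stereodefined tetrasubstituted diene. The step exploits the trans-fused cyclohexene ring B with its quaternary C10: a chiral amine catalyst sets C5 and C10 in one operation. Oxidative loss of the formyl carbon then gives a C6 ketone, which moves the alkene to C7=C8 and delivers the axial C6 oxygen; a Julia–Kocienski olefination adds the dienol side chain.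

Key step: step 7

Numbering used below: ring A is C1–C5 with C10 (C4 carries the two methyl groups, C10 the angular methyl); ring B is C5–C10 (C6 carries the secondary acetate, C8 the CH2OAc carbon C17, C9 the side chain C11–C15 with the carbinol C13). TBS is tert-butyl(dimethyl)silyl, PMB is 4-methoxybenzyl.

Assumption: the sense of induction of the imidazolidinone (step 7), of the Trost ligand (step 11) and of the diol auxiliary in the first fallback is taken from the usual models for these controllers; where a model does not hold for these substrates, the mirror-image controller is used.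

Step 1
Reactants: 1 2,2-dimethylpent-4-enal; 2 diethyl {2-[methoxy(methyl)amino]-2-oxoethyl}phosphonate
Product: 3 (2E)-N-methoxy-N,4,4-trimethylhepta-2,6-dienamide
Conditions: NaH, THF, 0 °C to rt
Reagents that add atoms: none
Why: Horner–Wadsworth–Emmons olefination of the non-enolisable α-quaternary aldehyde with the stabilised phosphonate anion should give the E-enamide through the reversible, thermodynamically controlled addition–elimination, and the Weinreb amide is chosen because it survives step 3 and is reduced to the enal in step 4.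

Step 2
Reactants: 4 methyl but-2-ynoate
Product: 5 methyl (2E)-2,3-dibromobut-2-enoate
Conditions: Br2, CH2Cl2, 0 °C to rt, dark
Reagents that add atoms: bromine, BrBr
Why: Electrophilic anti addition of bromine to the alkyne (bromonium ion opened from the opposite face) should give the E-dibromide, whose geometry is carried into the tetrasubstituted C9=C10 alkene of the diene.

Step 3
Reactants: 3 (2E)-N-methoxy-N,4,4-trimethylhepta-2,6-dienamide; 5 methyl (2E)-2,3-dibromobut-2-enoate
Product: 7 methyl (2E,8E)-2-bromo-10-[methoxy(methyl)amino]-3,7,7-trimethyl-10-oxodeca-2,8-dienoate, via B-alkyl-9-borabicyclononane 6 (not isolated)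
Conditions: 9-BBN, THF, 0 °C to rt; then 5 (1.2 equiv), PdCl2(dppf) (5 mol%), K3PO4 (3 M in water), DMF, rt
Reagents that add atoms: none
Why: Anti-Markovnikov hydroboration of the only unhindered terminal alkene is followed by B-alkyl Suzuki–Miyaura coupling, in which oxidative addition should take place at the more electrophilic β-C–Br bond of the enoate (as in related α,β-dibromo enoates and dibromobutenolides) and the coupling proceeds with retention, so that the new chain (C1) lies cis to the ester (C11).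

Step 4
Reactants: 7 methyl (2E,8E)-2-bromo-10-[methoxy(methyl)amino]-3,7,7-trimethyl-10-oxodeca-2,8-dienoate
Product: 8 (2E,8E)-9-bromo-10-hydroxy-4,4,8-trimethyldeca-2,8-dienal
Conditions: i-Bu2AlH (3.5 equiv), CH2Cl2, −78 °C; aqueous potassium sodium tartrate work-up
Reagents that add atoms: none
Why: Hydride reduction with i-Bu2AlH should take the enoate to the allylic alcohol while the Weinreb amide stops at the chelated tetrahedral aluminate, which releases the E-enal only on work-up, and the alkenyl bromide and both alkene geometries are untouched.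

Step 5
Reactants: 9 tert-butyl(dimethyl)(prop-2-yn-1-yloxy)silane
Product: 10 tributyl[3-{[tert-butyl(dimethyl)silyl]oxy}prop-1-en-2-yl]stannane
Conditions: Bu3SnH, Mo(CO)3(CNtBu)3 (2 mol%), hydroquinone, THF, 55 °C
Reagents that add atoms: tributyltin hydride, CCCC[SnH](CCCC)CCCC
Why: Molybdenum-catalysed syn hydrostannation of the propargylic ether should deliver tin to the internal carbon (α-selective hydrostannation), which gives the 1,1-disubstituted alkenylstannane needed for C8 with its C17 oxygen.

Step 6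
Reactants: 8 (2E,8E)-9-bromo-10-hydroxy-4,4,8-trimethyldeca-2,8-dienal; 10 tributyl[3-{[tert-butyl(dimethyl)silyl]oxy}prop-1-en-2-yl]stannane
Product: 11 (2E,8Z)-10-({[tert-butyl(dimethyl)silyl]oxy}methyl)-9-(hydroxymethyl)-4,4,8-trimethylundeca-2,8,10-trienal
Conditions: Pd2(dba)3 (5 mol%), AsPh3, CuI (20 mol%), NMP, 45 °C
Reagents that add atoms: none
Why: Copper-assisted Stille coupling joins C8 to C9 with retention of the alkene geometry, so the C10 methyl group ends cis to C8 (inside position of the diene) and the tether ends outside, and the mild temperature keeps the uncatalysed cycloaddition of the product negligible.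

Step 7
Reactants: 11 (2E,8Z)-10-({[tert-butyl(dimethyl)silyl]oxy}methyl)-9-(hydroxymethyl)-4,4,8-trimethylundeca-2,8,10-trienal
Product: 12 (1R,4aR,8aR)-3-({[tert-butyl(dimethyl)silyl]oxy}methyl)-4-(hydroxymethyl)-4a,8,8-trimethyl-1,2,4a,5,6,7,8,8a-octahydronaphthalene-1-carbaldehyde
Conditions: (2R,5R)-5-benzyl-2-tert-butyl-3-methylimidazolidin-4-one·HClO4 (20 mol%), MeCN/H2O 98:2, 4 °C to rt
Reagents that add atoms: none
Why: The enal condenses reversibly with the imidazolidinone to an E-configured iminium ion whose lowered LUMO lets the electron-rich tetrasubstituted diene add in an asynchronous, concerted intramolecular Diels–Alder reaction, C5 (the iminium β-carbon) bonding to the nucleophilic terminus C10 and C6 to C7, before hydrolysis returns the catalyst. The closest known reaction type is the amine-catalysed (iminium) intramolecular Diels–Alder reaction of 2,8,10-trienals to trans-fused decalins, and thermal cycloadditions of this tether type are known to build angular-methyl quaternary centres. Ring A closes as the six-membered ring spanned by the four-carbon tether C1–C4 through the C5–C10 bond (helped by the C4 gem-dimethyl group), and ring B closes as the cyclohexene of the [4+2] addition through C5–C10 and C6–C7. The trans relation of C5–H and C10–CH3 follows from the endo transition state (iminium under the diene) with the tether outside and the methyl group inside at the diene terminus, the C6 centre follows from the E dienophile (and is erased in step 8), and the absolute configuration is set by the benzyl group of the (2R,5R) catalyst, which blocks one face of the iminium ion. The step needs endo over exo selectivity, facial selectivity and enough reactivity at two hindered carbons; the E enal, the defined 8Z diene geometry, the rigid catalyst and the entropic help of the tether should secure them, and the uncatalysed background reaction should be slow at this temperature.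

Step 8
Reactants: 12 (1R,4aR,8aR)-3-({[tert-butyl(dimethyl)silyl]oxy}methyl)-4-(hydroxymethyl)-4a,8,8-trimethyl-1,2,4a,5,6,7,8,8a-octahydronaphthalene-1-carbaldehyde
Product: 14 (4S,4aS,8aR)-3-({[tert-butyl(dimethyl)silyl]oxy}methyl)-4-(hydroxymethyl)-4a,8,8-trimethyl-4a,5,6,7,8,8a-hexahydronaphthalen-1(4H)-one, via deconjugated ketone 13 (not isolated)
Conditions: Cu(OAc)2 (10 mol%), 2,2′-bipyridine (10 mol%), DABCO, O2 (1 atm), DMF, 40 °C; then crude in CH2Cl2, DBU (20 mol%), 0 °C, AcOH quench
Reagents that add atoms: dioxygen, O=O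
Why: Copper-catalysed aerobic deformylation (Van Rheenen type: the copper enolate is oxygenated to an α-hydroperoxy aldehyde that fragments to the ketone and formic acid) gives the β,γ-unsaturated C6 ketone, and base-mediated conjugation through the dienolate then protonates C9 on the face anti to the angular methyl group, which sets 9S kinetically while the C8=C9 alkene moves to C7=C8.

Step 9
Reactants: 14 (4S,4aS,8aR)-3-({[tert-butyl(dimethyl)silyl]oxy}methyl)-4-(hydroxymethyl)-4a,8,8-trimethyl-4a,5,6,7,8,8a-hexahydronaphthalen-1(4H)-one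
Product: 15 (1S,4S,4aS,8aR)-3-({[tert-butyl(dimethyl)silyl]oxy}methyl)-4-(hydroxymethyl)-4a,8,8-trimethyl-1,4,4a,5,6,7,8,8a-octahydronaphthalen-1-ol
Conditions: NaBH4, CeCl3·7H2O, MeOH, −78 to −40 °C
Reagents that add atoms: none
Why: Luche 1,2-reduction: hydride should add to the C6 carbonyl from the face anti to the axial C10 methyl and the syn C4 methyl group, which gives the axial 6S alcohol cis to the angular methyl, and the now sp3 C6 ends the risk of epimerisation at C9.

Step 10
Reactants: 15 (1S,4S,4aS,8aR)-3-({[tert-butyl(dimethyl)silyl]oxy}methyl)-4-(hydroxymethyl)-4a,8,8-trimethyl-1,4,4a,5,6,7,8,8a-octahydronaphthalen-1-ol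
Product: 16 (1S,4S,4aR,8aR)-2-({[tert-butyl(dimethyl)silyl]oxy}methyl)-4-hydroxy-5,5,8a-trimethyl-1,4,4a,5,6,7,8,8a-octahydronaphthalene-1-carbaldehyde
Conditions: TEMPO (10 mol%), PhI(OAc)2, CH2Cl2, rt
Reagents that add atoms: none
Why: Oxoammonium (TEMPO) oxidation is selective for the primary C11 alcohol over the hindered axial secondary allylic alcohol and is run without base, so the α-stereocentre C9 of the β,γ-unsaturated aldehyde should survive.

Step 11
Reactants: 17 2-methyl-2-vinyloxirane (racemic); 18 (4-methoxyphenyl)methanol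
Product: 19 (2S)-2-[(4-methoxyphenyl)methoxy]-2-methylbut-3-en-1-ol
Conditions: Pd2(dba)3·CHCl3 (1 mol%), (R,R)-DACH-phenyl Trost ligand (3 mol%), BEt3 (1 mol%), CH2Cl2, rt
Reagents that add atoms: none
Why: Palladium-catalysed dynamic kinetic asymmetric allylic etherification (Trost): the racemic vinyl epoxide ionises to rapidly interconverting π-allyl complexes and the boron-bound alkoxide is delivered to the tertiary terminus under control of the chiral ligand, which sets the future C13 centre as S.

Step 12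
Reactants: 19 (2S)-2-[(4-methoxyphenyl)methoxy]-2-methylbut-3-en-1-ol; 20 1-phenyl-1H-tetrazole-5-thiol
Product: 22 5-{[(2S)-2-[(4-methoxyphenyl)methoxy]-2-methylbut-3-en-1-yl]sulfanyl}-1-phenyl-1H-tetrazole, via neopentyl triflate 21 (not isolated)
Conditions: Tf2O, 2,6-lutidine, CH2Cl2, −78 °C; then 20, Et3N, DMF, −78 °C to rt
Reagents that add atoms: none
Why: The primary alcohol is activated as its triflate and displaced by the soft tetrazolyl thiolate in an SN2 reaction that tolerates the neopentyl position, and the adjacent quaternary stereocentre is not involved.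

Step 13
Reactants: 22 5-{[(2S)-2-[(4-methoxyphenyl)methoxy]-2-methylbut-3-en-1-yl]sulfanyl}-1-phenyl-1H-tetrazole
Product: 23 5-{[(2S)-2-[(4-methoxyphenyl)methoxy]-2-methylbut-3-en-1-yl]sulfonyl}-1-phenyl-1H-tetrazole
Conditions: (NH4)6Mo7O24·4H2O (10 mol%), H2O2 (30% in water), EtOH, 0 °C to rt
Reagents that add atoms: hydrogen peroxide, OO
Why: Molybdate-catalysed peroxide oxidation of the sulfide to the sulfone is chemoselective in the presence of the terminal alkene and the PMB ether and gives the Julia–Kocienski reagent.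

Step 14
Reactants: 16 (1S,4S,4aR,8aR)-2-({[tert-butyl(dimethyl)silyl]oxy}methyl)-4-hydroxy-5,5,8a-trimethyl-1,4,4a,5,6,7,8,8a-octahydronaphthalene-1-carbaldehyde; 23 5-{[(2S)-2-[(4-methoxyphenyl)methoxy]-2-methylbut-3-en-1-yl]sulfonyl}-1-phenyl-1H-tetrazole
Product: 24 (1S,4S,4aS,8aR)-3-({[tert-butyl(dimethyl)silyl]oxy}methyl)-4-{(1E,3S)-3-[(4-methoxyphenyl)methoxy]-3-methylpenta-1,4-dien-1-yl}-4a,8,8-trimethyl-1,4,4a,5,6,7,8,8a-octahydronaphthalen-1-ol
Conditions: 23 (2.2 equiv), KN(SiMe3)2 (2.1 equiv), DME, −78 °C; then 16, −78 °C to rt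
Reagents that add atoms: none
Why: Julia–Kocienski olefination: the metalated phenyltetrazolyl sulfone adds to the aldehyde, and Smiles rearrangement with loss of SO2 and the tetrazolone gives the E-alkene C11=C12 by the open transition state favoured with the potassium base in DME, one equivalent of the anion being spent on the free C6 hydroxyl.

Step 15
Reactants: 24 (1S,4S,4aS,8aR)-3-({[tert-butyl(dimethyl)silyl]oxy}methyl)-4-{(1E,3S)-3-[(4-methoxyphenyl)methoxy]-3-methylpenta-1,4-dien-1-yl}-4a,8,8-trimethyl-1,4,4a,5,6,7,8,8a-octahydronaphthalen-1-ol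
Product: 25 (1S,4S,4aS,8aR)-3-(hydroxymethyl)-4-{(1E,3S)-3-[(4-methoxyphenyl)methoxy]-3-methylpenta-1,4-dien-1-yl}-4a,8,8-trimethyl-1,4,4a,5,6,7,8,8a-octahydronaphthalen-1-ol
Conditions: Bu4NF, THF, 0 °C to rt
Reagents that add atoms: none
Why: Fluoride-induced cleavage of the primary allylic silyl ether frees the C17 hydroxyl while the PMB ether and the skipped diene are inert.

Step 16
Reactants: 25 (1S,4S,4aS,8aR)-3-(hydroxymethyl)-4-{(1E,3S)-3-[(4-methoxyphenyl)methoxy]-3-methylpenta-1,4-dien-1-yl}-4a,8,8-trimethyl-1,4,4a,5,6,7,8,8a-octahydronaphthalen-1-ol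
Product: 26 [(1S,4S,4aR,8aS)-4-(acetyloxy)-1-{(1E,3S)-3-[(4-methoxyphenyl)methoxy]-3-methylpenta-1,4-dien-1-yl}-5,5,8a-trimethyl-1,4,4a,5,6,7,8,8a-octahydronaphthalen-2-yl]methyl acetate
Conditions: Ac2O, pyridine, DMAP (10 mol%), CH2Cl2, rt
Reagents that add atoms: acetic anhydride, CC(=O)OC(C)=O
Why: DMAP-catalysed acylation esterifies the primary C17 and the hindered axial C6 hydroxyl in one operation, and the tertiary C13 oxygen is still masked so forcing conditions cannot touch it.

Step 17
Reactants: 26 [(1S,4S,4aR,8aS)-4-(acetyloxy)-1-{(1E,3S)-3-[(4-methoxyphenyl)methoxy]-3-methylpenta-1,4-dien-1-yl}-5,5,8a-trimethyl-1,4,4a,5,6,7,8,8a-octahydronaphthalen-2-yl]methyl acetate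
Product: 27 [(1S,4S,4aR,8aS)-4-(acetyloxy)-1-[(1E,3S)-3-hydroxy-3-methylpenta-1,4-dien-1-yl]-5,5,8a-trimethyl-1,4,4a,5,6,7,8,8a-octahydronaphthalen-2-yl]methyl acetate (CNP0103498.1)
Conditions: DDQ, CH2Cl2/pH 7 phosphate buffer, 0 °C
Reagents that add atoms: none
Why: Oxidative cleavage of the PMB ether by DDQ (hydride abstraction to the oxocarbenium ion and hydrolysis) releases the tertiary bis-allylic alcohol under neutral conditions that spare the acetates and avoid ionisation at C13.

Compound list
1 | 2,2-dimethylpent-4-enal | C=CCC(C)(C)C=O | starting material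
2 | diethyl {2-[methoxy(methyl)amino]-2-oxoethyl}phosphonate | CCOP(=O)(OCC)CC(=O)N(C)OC | starting material
3 | (2E)-N-methoxy-N,4,4-trimethylhepta-2,6-dienamide | C=CCC(C)(C)/C=C/C(=O)N(C)OC | intermediate
4 | methyl but-2-ynoate | CC#CC(=O)OC | starting material
5 | methyl (2E)-2,3-dibromobut-2-enoate | COC(=O)/C(Br)=C(\Br)C | intermediate
6 | 9-[(5E)-7-[methoxy(methyl)amino]-4,4-dimethyl-7-oxohept-5-en-1-yl]-9-borabicyclo[3.3.1]nonane | CON(C)C(=O)/C=C/C(C)(C)CCCB1C2CCCC1CCC2 | intermediate
7 | methyl (2E,8E)-2-bromo-10-[methoxy(methyl)amino]-3,7,7-trimethyl-10-oxodeca-2,8-dienoate | COC(=O)/C(Br)=C(\CCCC(C)(C)/C=C/C(=O)N(C)OC)C | intermediate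
8 | (2E,8E)-9-bromo-10-hydroxy-4,4,8-trimethyldeca-2,8-dienal | O=C/C=C/C(C)(C)CCC/C(C)=C(Br)\CO | intermediate
9 | tert-butyl(dimethyl)(prop-2-yn-1-yloxy)silane | C#CCO[Si](C)(C)C(C)(C)C | starting material
10 | tributyl[3-{[tert-butyl(dimethyl)silyl]oxy}prop-1-en-2-yl]stannane | C=C(CO[Si](C)(C)C(C)(C)C)[Sn](CCCC)(CCCC)CCCC | intermediate
11 | (2E,8Z)-10-({[tert-butyl(dimethyl)silyl]oxy}methyl)-9-(hydroxymethyl)-4,4,8-trimethylundeca-2,8,10-trienal | O=C/C=C/C(C)(C)CCC/C(C)=C(CO)/C(=C)CO[Si](C)(C)C(C)(C)C | intermediate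
12 | (1R,4aR,8aR)-3-({[tert-butyl(dimethyl)silyl]oxy}methyl)-4-(hydroxymethyl)-4a,8,8-trimethyl-1,2,4a,5,6,7,8,8a-octahydronaphthalene-1-carbaldehyde | O=C[C@@H]1CC(CO[Si](C)(C)C(C)(C)C)=C(CO)[C@]2(C)CCCC(C)(C)[C@@H]12 | intermediate
13 | (4aR,8aR)-3-({[tert-butyl(dimethyl)silyl]oxy}methyl)-4-(hydroxymethyl)-4a,8,8-trimethyl-4a,5,6,7,8,8a-hexahydronaphthalen-1(2H)-one | O=C1CC(CO[Si](C)(C)C(C)(C)C)=C(CO)[C@]2(C)CCCC(C)(C)[C@@H]12 | intermediate
14 | (4S,4aS,8aR)-3-({[tert-butyl(dimethyl)silyl]oxy}methyl)-4-(hydroxymethyl)-4a,8,8-trimethyl-4a,5,6,7,8,8a-hexahydronaphthalen-1(4H)-one | O=C1C=C(CO[Si](C)(C)C(C)(C)C)[C@@H](CO)[C@]2(C)CCCC(C)(C)[C@@H]12 | intermediate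
15 | (1S,4S,4aS,8aR)-3-({[tert-butyl(dimethyl)silyl]oxy}methyl)-4-(hydroxymethyl)-4a,8,8-trimethyl-1,4,4a,5,6,7,8,8a-octahydronaphthalen-1-ol | O[C@H]1C=C(CO[Si](C)(C)C(C)(C)C)[C@@H](CO)[C@]2(C)CCCC(C)(C)[C@@H]12 | intermediate
16 | (1S,4S,4aR,8aR)-2-({[tert-butyl(dimethyl)silyl]oxy}methyl)-4-hydroxy-5,5,8a-trimethyl-1,4,4a,5,6,7,8,8a-octahydronaphthalene-1-carbaldehyde | O[C@H]1C=C(CO[Si](C)(C)C(C)(C)C)[C@@H](C=O)[C@]2(C)CCCC(C)(C)[C@@H]12 | intermediate
17 | 2-methyl-2-vinyloxirane (racemic) | C=CC1(C)CO1 | starting material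
18 | (4-methoxyphenyl)methanol | COc1ccc(CO)cc1 | starting material
19 | (2S)-2-[(4-methoxyphenyl)methoxy]-2-methylbut-3-en-1-ol | C=C[C@](C)(OCc1ccc(OC)cc1)CO | intermediate
20 | 1-phenyl-1H-tetrazole-5-thiol | Sc1nnnn1-c1ccccc1 | starting material
21 | (2S)-2-[(4-methoxyphenyl)methoxy]-2-methylbut-3-en-1-yl trifluoromethanesulfonate | C=C[C@](C)(OCc1ccc(OC)cc1)COS(=O)(=O)C(F)(F)F | intermediate
22 | 5-{[(2S)-2-[(4-methoxyphenyl)methoxy]-2-methylbut-3-en-1-yl]sulfanyl}-1-phenyl-1H-tetrazole | C=C[C@](C)(OCc1ccc(OC)cc1)CSc1nnnn1-c1ccccc1 | intermediate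
23 | 5-{[(2S)-2-[(4-methoxyphenyl)methoxy]-2-methylbut-3-en-1-yl]sulfonyl}-1-phenyl-1H-tetrazole | C=C[C@](C)(OCc1ccc(OC)cc1)CS(=O)(=O)c1nnnn1-c1ccccc1 | intermediate
24 | (1S,4S,4aS,8aR)-3-({[tert-butyl(dimethyl)silyl]oxy}methyl)-4-{(1E,3S)-3-[(4-methoxyphenyl)methoxy]-3-methylpenta-1,4-dien-1-yl}-4a,8,8-trimethyl-1,4,4a,5,6,7,8,8a-octahydronaphthalen-1-ol | C=C[C@](C)(OCc1ccc(OC)cc1)/C=C/[C@@H]1C(CO[Si](C)(C)C(C)(C)C)=C[C@H](O)[C@@H]2C(C)(C)CCC[C@@]12C | intermediate
25 | (1S,4S,4aS,8aR)-3-(hydroxymethyl)-4-{(1E,3S)-3-[(4-methoxyphenyl)methoxy]-3-methylpenta-1,4-dien-1-yl}-4a,8,8-trimethyl-1,4,4a,5,6,7,8,8a-octahydronaphthalen-1-ol | C=C[C@](C)(OCc1ccc(OC)cc1)/C=C/[C@@H]1C(CO)=C[C@H](O)[C@@H]2C(C)(C)CCC[C@@]12C | intermediate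
26 | [(1S,4S,4aR,8aS)-4-(acetyloxy)-1-{(1E,3S)-3-[(4-methoxyphenyl)methoxy]-3-methylpenta-1,4-dien-1-yl}-5,5,8a-trimethyl-1,4,4a,5,6,7,8,8a-octahydronaphthalen-2-yl]methyl acetate | C=C[C@](C)(OCc1ccc(OC)cc1)/C=C/[C@@H]1C(COC(C)=O)=C[C@H](OC(C)=O)[C@@H]2C(C)(C)CCC[C@@]12C | intermediate
27 | [(1S,4S,4aR,8aS)-4-(acetyloxy)-1-[(1E,3S)-3-hydroxy-3-methylpenta-1,4-dien-1-yl]-5,5,8a-trimethyl-1,4,4a,5,6,7,8,8a-octahydronaphthalen-2-yl]methyl acetate | C=C[C@](C)(O)/C=C/[C@@H]1C(COC(C)=O)=C[C@H](OC(C)=O)[C@@H]2C(C)(C)CCC[C@@]12C | target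

Total step count: 17.
Longest linear sequence: 12 steps from compound 1 (steps 1, 3, 4, 6, 7, 8, 9, 10, 14, 15, 16, 17).

Steps most likely to fail

Step 7. The diene terminus C10 and the dienophile carbon C5 are both hindered, so iminium activation may not give a useful rate; if the temperature has to be raised, the uncatalysed pathway and the exo mode could erode the enantiomeric and diastereomeric purity. The fallback replaces catalyst control by auxiliary control in an ionic Diels–Alder reaction. It sets out from 11. Acetalisation with the bis(trimethylsilyl) ether of (1R,2R)-1,2-diphenylethane-1,2-diol and catalytic Me3SiOTf in CH2Cl2 at −78 °C should give the chiral enal acetal F1. More Me3SiOTf ionises the acetal to a dioxolanyl-stabilised allyl cation, a far stronger dienophile, which should close both rings at −78 °C under the facial bias of the C2-symmetric diol to the cycloadduct acetal F2. Mild aqueous acid then hydrolyses the acetal and the transient silyl ether, and the route is rejoined at 12.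

Step 8. Prolonged base contact can equilibrate C9 through the extended dienolate (the epimer with the axial C9 substituent may be the more stable one), and the conjugation may stop short. The fallback separates the two events and makes the protonation strictly kinetic. It sets out from 13, isolated by stopping before the DBU treatment. Me3SiOTf and Et3N in CH2Cl2 at −78 °C should give the bis(trimethylsilyl) dienol ether F3 (silylated at the C6 dienol oxygen and at the C11 hydroxyl). Cold dilute HCl in THF then protonates the γ-carbon C9 irreversibly from the face anti to the angular methyl and removes both trimethylsilyl groups, and the route is rejoined at 14.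

Step 14. The β,γ-unsaturated aldehyde may be enolised by the metalated sulfone (loss of the C9 configuration or conjugation), and the metalated sulfone may expel its β-alkoxide before it adds. The fallback inverts the polarity of the olefination. It sets out from 15 and from 19. Mitsunobu reaction of the primary alcohol of 15 with 20 (PPh3, diisopropyl azodicarboxylate, THF) should give the sulfide F4, and molybdate-catalysed peroxide oxidation the sulfone F5. Dess–Martin oxidation of 19 gives the non-enolisable α-alkoxy aldehyde F6. Metalation of F5 with KN(SiMe3)2 in DME at −78 °C and addition of F6 should give the E-alkene, and the route is rejoined at 24.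

Further compounds
F1 | step 7 | (4R,5R)-2-[(1E,7Z)-9-({[tert-butyl(dimethyl)silyl]oxy}methyl)-8-(hydroxymethyl)-3,3,7-trimethyldeca-1,7,9-trien-1-yl]-4,5-diphenyl-1,3-dioxolane | C1(/C=C/C(C)(C)CCC/C(C)=C(CO)/C(=C)CO[Si](C)(C)C(C)(C)C)O[C@H](c2ccccc2)[C@@H](c2ccccc2)O1
F2 | step 7 | (4R,5R)-2-[(1R,4aR,8aR)-3-({[tert-butyl(dimethyl)silyl]oxy}methyl)-4-(hydroxymethyl)-4a,8,8-trimethyl-1,2,4a,5,6,7,8,8a-octahydronaphthalen-1-yl]-4,5-diphenyl-1,3-dioxolane | C1([C@@H]2CC(CO[Si](C)(C)C(C)(C)C)=C(CO)[C@]3(C)CCCC(C)(C)[C@@H]23)O[C@H](c4ccccc4)[C@@H](c4ccccc4)O1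
F3 | step 8 | (4aR,8aR)-3-({[tert-butyl(dimethyl)silyl]oxy}methyl)-4a,8,8-trimethyl-1-[(trimethylsilyl)oxy]-4-{[(trimethylsilyl)oxy]methyl}-4a,5,6,7,8,8a-hexahydronaphthalene | C[Si](C)(C)OC1=CC(CO[Si](C)(C)C(C)(C)C)=C(CO[Si](C)(C)C)[C@]2(C)CCCC(C)(C)[C@@H]12
F4 | step 14 | (1S,4S,4aR,8aR)-3-({[tert-butyl(dimethyl)silyl]oxy}methyl)-4a,8,8-trimethyl-4-{[(1-phenyl-1H-tetrazol-5-yl)sulfanyl]methyl}-1,4,4a,5,6,7,8,8a-octahydronaphthalen-1-ol | O[C@H]1C=C(CO[Si](C)(C)C(C)(C)C)[C@@H](CSc3nnnn3-c3ccccc3)[C@]2(C)CCCC(C)(C)[C@@H]12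
F5 | step 14 | (1S,4S,4aR,8aR)-3-({[tert-butyl(dimethyl)silyl]oxy}methyl)-4a,8,8-trimethyl-4-{[(1-phenyl-1H-tetrazol-5-yl)sulfonyl]methyl}-1,4,4a,5,6,7,8,8a-octahydronaphthalen-1-ol | O[C@H]1C=C(CO[Si](C)(C)C(C)(C)C)[C@@H](CS(=O)(=O)c3nnnn3-c3ccccc3)[C@]2(C)CCCC(C)(C)[C@@H]12
F6 | step 14 | (2S)-2-[(4-methoxyphenyl)methoxy]-2-methylbut-3-enal | C=C[C@](C)(OCc1ccc(OC)cc1)C=O
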